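**Strategy.** The route rests on cutting ring A of the trans-decalin (the cyclohexane carrying the 1,3-diol and the secondary methyl; C1 is the acyl-bearing quaternary carbon) at two bonds, the ring-fusion bond C4a–C8a and C7–C8. One anionic formal (4+2) annulation makes both: an ester trienolate adds through C4a to C8a of an α,β-unsaturated δ-lactone and the lactone enolate (C8) then acylates the ester carbon (C7), so rings B and A close together. The step exploits the C7 oxygen (an ester in the precursor) and the C1 methyl, which is the lactone CH2O and forces cis-annulation. The precursor is a monocyclic dihydropyranone carrying a dienoate chain. Tetronate coupling, Z-selective ring-closing metathesis and deprotection finish the synthesis.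

Key step: step 10

Remarks on the chemistry. Decalin locants follow naphthalene: C1 (quaternary, acyl-bearing), C2 (CH carrying the macrocycle CH2), C3=C4, C4a, C5 (OH), C6 (Me), C7 (OH), C8 (CH2), C8a; β is the face of the C1 carbonyl-derived substituent, α the opposite face. Assumption: the 3-acyltetronic acid is drawn as the enol tautomer of the target SMILES; 4–7 are carried as epimer mixtures at the acidic malonate carbon, 31 and 34 as epimer mixtures at a centre that is later destroyed or reset.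

Step 1
Reactants: 1 3-[(tert-butyldimethylsilyl)oxy]propanal
Product: 2 (2E)-5-[(tert-butyldimethylsilyl)oxy]pent-2-enal
Conditions: Ph3P=CHCHO, toluene, 80 °C
Reagents that add atoms: (triphenylphosphoranylidene)acetaldehyde, O=CC=P(c1ccccc1)(c1ccccc1)c1ccccc1
Why: Wittig olefination with a stabilised formyl ylide should give the E-enal by two-carbon homologation.

Step 2
Reactants: 2 (2E)-5-[(tert-butyldimethylsilyl)oxy]pent-2-enal; 3 tert-butyl methyl propanedioate
Product: 4 tert-butyl methyl 2-[(3S)-1-silyloxy-5-oxopentan-3-yl]propanedioate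
Conditions: (R)-2-[diphenyl(trimethylsilyloxy)methyl]pyrrolidine (10 mol %), PhCO2H (10 mol %), EtOH, 0 °C
Reagents that add atoms: none
Why: Iminium-catalysed asymmetric Michael addition of a malonate to an enal; the diarylsilyloxymethyl group of the (R)-catalyst shields one face of the E-iminium ion, so the malonate should add to the other face and set the (S) centre (future C2).

Step 3
Reactants: 4 Michael adduct aldehyde
Product: 5 tert-butyl methyl 2-[(3R)-1-silyloxyhex-5-en-3-yl]propanedioate
Conditions: Ph3PCH3Br, KHMDS (2.3 equiv each), THF, −78 → 0 °C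
Reagents that add atoms: methyltriphenylphosphonium bromide (as its ylide), C[P+](c1ccccc1)(c1ccccc1)c1ccccc1.[Br-]
Why: Wittig methylenation turns the aldehyde into the terminal alkene that later serves as the allyl group for metathesis; the excess ylide covers the acidic malonate C–H.

Step 4
Reactants: 5 silyl ether diester
Product: 7 tert-butyl (4R)-2-oxo-4-(prop-2-en-1-yl)oxane-3-carboxylate, via hydroxy diester 6 (not isolated)
Conditions: p-TsOH·H2O (5 mol %), MeOH, 23 °C; then toluene, 45 °C, reduced pressure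
Reagents that add atoms: none
Why: Acid-catalysed desilylation followed by lactonisation (intramolecular transesterification) of the δ-hydroxy ester; only the methyl ester should be attacked, the tert-butyl ester being inert.

Step 5
Reactants: 7 lactone ester
Product: 8 tert-butyl (3S,4R)-2-oxo-4-(prop-2-en-1-yl)-3-{[(triisopropylsilyl)oxy]methyl}oxane-3-carboxylate
Conditions: K2CO3, i-Pr3SiOCH2Cl, DMF, 0 → 23 °C
Reagents that add atoms: (triisopropylsiloxy)methyl chloride, ClCO[Si](C(C)C)(C(C)C)C(C)C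
Why: C-alkylation of the malonate-type lactone enolate with an alkoxymethyl chloride; the electrophile should enter anti to the C4 allyl group and so set the quaternary centre (future C1) with the CH2O group trans to allyl.

Step 6
Reactants: 8 quaternary lactone
Product: 9 lactol, tert-butyl (3S,4R)-2-hydroxy-4-(prop-2-en-1-yl)-3-{[(triisopropylsilyl)oxy]methyl}oxane-3-carboxylate
Conditions: i-Bu2AlH (1.1 equiv), CH2Cl2, −78 °C; Rochelle salt
Reagents that add atoms: none
Why: Half-reduction of a lactone to the lactol with diisobutylaluminium hydride; the hindered tert-butyl ester should react much more slowly.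

Step 7
Reactants: 9 lactol
Product: 11 tert-butyl (3R)-3-[(3R)-1-hydroxyhex-5-en-3-yl]-6-oxo-3,6-dihydro-2H-pyran-3-carboxylate, via Z-enoate hydroxy ester 10 (not isolated)
Conditions: (CF3CH2O)2P(O)CH2CO2Me, KHMDS, 18-crown-6, THF, −78 °C; AcOH; then HF·pyridine, THF, 0 → 23 °C
Reagents that add atoms: methyl bis(2,2,2-trifluoroethyl)phosphonoacetate, COC(=O)CP(=O)(OCC(F)(F)F)OCC(F)(F)F
Why: Still–Gennari Z-selective Horner–Wadsworth–Emmons olefination of the open hydroxy-aldehyde form of the lactol, then desilylation; the freed CH2OH should lactonise onto the Z-enoate (only the Z isomer can), and the silyl ether prevents retro-aldol loss of formaldehyde under the basic olefination.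

Step 8
Reactants: 11 dihydropyranone alcohol
Product: 13 tert-butyl (3R)-6-oxo-3-[(2E,5R)-1-oxoocta-2,7-dien-5-yl]-3,6-dihydro-2H-pyran-3-carboxylate, via aldehyde 12 (not isolated)
Conditions: Dess–Martin periodinane, NaHCO3, CH2Cl2, 0 → 23 °C; then Ph3P=CHCHO, 40 °C
Reagents that add atoms: (triphenylphosphoranylidene)acetaldehyde, O=CC=P(c1ccccc1)(c1ccccc1)c1ccccc1
Why: One-pot Dess–Martin oxidation and Wittig homologation should give the E-enal without isolating the β-branched aldehyde.

Step 9
Reactants: 13 enal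
Product: 14 tert-butyl (3R)-3-[(4R,6E,8E)-10-ethoxy-9-methyl-10-oxodeca-1,6,8-trien-4-yl]-6-oxo-3,6-dihydro-2H-pyran-3-carboxylate
Conditions: Ph3P=C(CH3)CO2Et, CH2Cl2, 23 °C
Reagents that add atoms: ethyl 2-(triphenylphosphoranylidene)propanoate, CCOC(=O)C(C)=P(c1ccccc1)(c1ccccc1)c1ccccc1
Why: Wittig olefination with a stabilised α-methyl ylide should give the (E,E)-2-methyldienoate, the latent C4a–C5–C6–C7 unit.

Step 10
Reactants: 14 dienoate dihydropyranone
Product: 17 tricyclic β-keto lactone (4a,8a-trans octalin-7-one with C8–C(=O)–O–CH2–C1 lactone), via lithium trienolate 15 (not isolated), via lithium lactone enolate 16 (not isolated)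
Conditions: LDA (1.2 equiv), THF–DMPU (6:1), 5 mM, −78 °C; then −78 → 0 °C; aq. NH4Cl
Reagents that add atoms: none
Why: LDA removes an ε-hydrogen of the (2E,4E)-dienoate (kinetic deprotonation of E-enoates is known to give the Z enolate double bond, here C3=C4), the trienolate adds through its γ-carbon (C4a) to C8a of the tethered α,β-unsaturated δ-lactone, and the lactone enolate (C8) then acylates the ethyl ester (C7) with loss of ethoxide, driven by deprotonation of the β-keto lactone. The closest known reaction type is the Michael–Claisen (Michael–Dieckmann) annulation of stabilised ester anions with unsaturated esters, an anionic formal (4+2) cycloaddition of a 1-alkoxy-1-oxido diene. Ring B closes by a 6-exo-trig conjugate addition and ring A by a 6-exo-trig Dieckmann acylation. C8a is controlled by the lactone ring: the nucleophile hangs from the adjacent quaternary C1 and can reach C8a only on the face of its own tether (cis-annulation), which puts H-8a cis to the C1 ester and the lactone CH2O (the future methyl) axial on ring B. C4a follows from a chair-like transition state with the dienolate chain equatorial, because an axial chain would be syn-axial to the lactone CH2, and this gives the trans ring fusion. The step needs γ- over α-attack of the trienolate, secured by ring size (six- against eight-membered), and an s-cis dienolate for the acylation, secured because only that conformer can close while other Michael adducts can revert or re-enolise.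

Step 11
Reactants: 17 tricyclic β-keto lactone
Product: 19 tert-butyl 1α-(hydroxymethyl)-6-methyl-7-oxo-2β-(prop-2-en-1-yl)-1,2,4a,7,8,8a-hexahydronaphthalene-1β-carboxylate, via β-keto acid 18 (not isolated)
Conditions: NaCl, H2O, DMSO, 120 °C
Reagents that add atoms: none
Why: Krapcho-type hydrolytic opening of the β-keto lactone and decarboxylation of the β-keto acid removes the activating carbonyl from C8 and frees the C1 CH2OH.

Step 12
Reactants: 19 enone alcohol
Product: 20 mesylate, tert-butyl 1α-[(methanesulfonyloxy)methyl]-6-methyl-7-oxo-2β-(prop-2-en-1-yl)-1,2,4a,7,8,8a-hexahydronaphthalene-1β-carboxylate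
Conditions: MsCl, Et3N, CH2Cl2, 0 °C
Reagents that add atoms: methanesulfonyl chloride, CS(=O)(=O)Cl
Why: Sulfonylation of the primary alcohol gives a group that is inert in the next four steps and is later reduced to the C1 methyl.

Step 13
Reactants: 20 enone mesylate
Product: 21 7α-allylic alcohol
Conditions: NaBH4, CeCl3·7H2O, MeOH, −78 → −40 °C
Reagents that add atoms: none
Why: Luche 1,2-reduction; axial hydride delivery from the β face should give the equatorial 7α-alcohol.

Step 14
Reactants: 21 allylic alcohol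
Product: 22 5α,6α-epoxy-7α-alcohol
Conditions: m-CPBA (1.05 equiv), NaHCO3, CH2Cl2, 0 °C
Reagents that add atoms: 3-chloroperbenzoic acid, OOC(=O)c1cccc(Cl)c1
Why: Henbest hydroxyl-directed epoxidation should deliver oxygen syn to the 7α-OH, and the trisubstituted, hydroxyl-activated ring A alkene should react ahead of the ring B and allyl alkenes.

Step 15
Reactants: 22 epoxy alcohol
Product: 24 5α-silyloxy-6α-methyl-7α-alcohol, via silyloxy ketone 23 (not isolated)
Conditions: TBSOTf (1.3 equiv), i-Pr2NEt, 4 Å MS, CH2Cl2, −45 °C; then MeOH, NaBH4, −45 → −10 °C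
Reagents that add atoms: tert-butyldimethylsilyl trifluoromethanesulfonate, CC(C)(C)[Si](C)(C)OS(=O)(=O)C(F)(F)F
Why: Non-aldol aldol rearrangement (silyl triflate-promoted semipinacol 1,2-hydride shift of an epoxy silyl ether): the pseudoaxial H-7 migrates to C6 anti to the breaking C6–O bond, which sets the axial 6α-methyl with inversion and leaves the C5 oxygen as its α-silyl ether; reduction of the C7 ketone in the same flask by axial hydride attack should give the equatorial 7α-alcohol before the α-methyl centre can epimerise.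

Step 16
Reactants: 24 hydroxy silyl ether
Product: 25 5α,7α-bis(silyl ether) mesylate
Conditions: TBSOTf, 2,6-lutidine, CH2Cl2, 0 °C
Reagents that add atoms: tert-butyldimethylsilyl trifluoromethanesulfonate, CC(C)(C)[Si](C)(C)OS(=O)(=O)C(F)(F)F
Why: Silylation protects the secondary alcohol for the two later oxidations.

Step 17
Reactants: 25 bis(silyl ether) mesylate
Product: 26 tert-butyl 5α,7α-bis[(tert-butyldimethylsilyl)oxy]-1α,6α-dimethyl-2β-(prop-2-en-1-yl)-1,2,4a,5,6,7,8,8a-octahydronaphthalene-1β-carboxylate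
Conditions: NaI, Zn, HMPA, 105 °C
Reagents that add atoms: none
Why: Reductive removal of a hindered primary sulfonate (iodide displacement, then zinc reduction of the iodide) converts the tether CH2O into the C1 methyl without forming an alkoxide next to the leaving group.

Step 18
Reactants: 26 tert-butyl ester
Product: 27 primary alcohol, [5α,7α-bis(silyloxy)-1α,6α-dimethyl-2β-allyl-octahydronaphthalen-1β-yl]methanol
Conditions: LiAlH4, THF, 0 → 40 °C
Reagents that add atoms: none
Why: Hydride reduction of the hindered ester to the neopentyl alcohol.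

Step 19
Reactants: 27 primary alcohol
Product: 28 decalin-1β-carbaldehyde
Conditions: Dess–Martin periodinane, NaHCO3, CH2Cl2, 23 °C
Reagents that add atoms: none
Why: Dess–Martin oxidation gives the non-enolisable aldehyde needed for the tetronate coupling.

Step 20
Reactants: 29 4-methylphenol
Product: 30 4-methoxy-4-methylcyclohexa-2,5-dien-1-one
Conditions: PhI(OAc)2, MeOH, 0 °C
Reagents that add atoms: methanol, CO
Why: Oxidative dearomatisation of a para-substituted phenol in methanol gives the prochiral quinol ether.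

Step 21
Reactants: 30 dienone
Product: 31 (5R)-5-ethyl-4-methoxy-4-methylcyclohex-2-en-1-one
Conditions: Et2Zn, Cu(OTf)2 (2.5 mol %), (S,R,R)-O,O'-(1,1'-binaphthyl-2,2'-diyl) N,N-bis(1-phenylethyl)phosphoramidite (5 mol %), toluene, −25 °C; aq. NH4Cl
Reagents that add atoms: diethylzinc, CC[Zn]CC
Why: Copper-catalysed asymmetric conjugate addition desymmetrises the dienone; the ligand enantiomer that gives (S)-3-ethylcyclohexanone from cyclohexenone should set the (5R) centre here (future ethyl-bearing carbon), and the C4 configuration is irrelevant.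

Step 22
Reactants: 31 γ-methoxy enone
Product: 32 (5R)-5-ethyl-4-methylcyclohex-3-en-1-one
Conditions: SmI2 (2.2 equiv), THF–HMPA, t-BuOH, −78 °C
Reagents that add atoms: none
Why: Reductive cleavage of the γ-alkoxy group of an enone by samarium diiodide gives a dienolate whose kinetic α-protonation should furnish the β,γ-unsaturated ketone.

Step 23
Reactants: 32 β,γ-enone
Product: 34 (5R)-5-ethyl-4-methyl-2-(prop-2-en-1-yl)cyclohex-3-en-1-one, via lithium dienolate 33 (not isolated)
Conditions: LDA, THF, −78 °C; then allyl bromide, −78 → 0 °C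
Reagents that add atoms: allyl bromide, C=CCBr
Why: The doubly activated α-position is deprotonated and the extended dienolate is alkylated at its α-carbon; the new centre is reset in the next step.

Step 24
Reactants: 34 allyl ketone
Product: 35 (2R,5R)-5-ethyl-2,4-dimethyl-2-(prop-2-en-1-yl)cyclohex-3-en-1-one
Conditions: t-BuOK (1.05 equiv), MeI, THF, −20 °C
Reagents that add atoms: iodomethane, CI
Why: Deconjugative α-alkylation of the extended dienolate; iodomethane should approach anti to the pseudoaxial ethyl group, which sets the quaternary centre with methyl trans and allyl cis to ethyl.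

Step 25
Reactants: 35 quaternary ketone; 36 methyl prop-2-ynoate
Product: 38 methyl 3-[(1S,2R,5R)-5-ethyl-1-hydroxy-2,4-dimethyl-2-(prop-2-en-1-yl)cyclohex-3-en-1-yl]prop-2-ynoate, via lithium acetylide 37 (not isolated)
Conditions: 36, LiHMDS, THF, −78 °C; then 35, −78 °C; aq. NH4Cl
Reagents that add atoms: none
Why: 1,2-Addition of a lithium acetylide to the ketone; the small nucleophile should add anti to the α-allyl and the ethyl groups, which sets the future spiro centre.

Step 26
Reactants: 38 hydroxy ynoate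
Product: 39 (5S,6R,9R)-9-ethyl-4-methoxy-6,8-dimethyl-6-(prop-2-en-1-yl)-1-oxaspiro[4.5]deca-3,7-dien-2-one
Conditions: NaOMe, MeOH, 0 → 23 °C
Reagents that add atoms: methanol (as sodium methoxide), CO
Why: Conjugate addition of methoxide to the ynoate followed by lactonisation of the tertiary alkoxide gives the 4-methoxy spirobutenolide (methyl tetronate).

Step 27
Reactants: 39 spiro methyl tetronate; 28 decalin aldehyde
Product: 41 secondary carbinol joining tetronate C3 to decalin C1, via 3-lithio tetronate 40 (not isolated)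
Conditions: 39, LDA, THF, −78 °C; then 28, −78 → −40 °C; aq. NH4Cl
Reagents that add atoms: none
Why: Lithiation of the methyl tetronate at C3 and 1,2-addition to the non-enolisable aldehyde; the carbinol configuration is of no consequence because it is oxidised next.

Step 28
Reactants: 41 carbinol
Product: 42 3-acyl-4-methoxy tetronate (bis-allyl ketone)
Conditions: Dess–Martin periodinane, NaHCO3, CH2Cl2, 23 °C
Reagents that add atoms: none
Why: Dess–Martin oxidation of the secondary alcohol to the acyl tetronate.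

Step 29
Reactants: 42 bis-allyl ketone
Product: 43 eleven-membered macrocycle with Z olefin
Conditions: Z-selective cyclometalated ruthenium nitrate catalyst Ru(O2NO)(=CH-C6H4-2-O-i-Pr)(C,C-chelating 1-(adamantan-1-yl)-3-(2,6-diisopropylphenyl)imidazolidin-2-ylidene) (7.5 mol %), ClCH2CH2Cl, 1 mM, 60 °C, static vacuum
Reagents that add atoms: none
Why: Ring-closing metathesis of the two allyl groups; the kinetically Z-selective catalyst together with the strain of an E olefin in the eleven-membered ring should give the Z alkene, and the ring and trisubstituted alkenes are unreactive.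

Step 30
Reactants: 43 macrocyclic methyl tetronate
Product: 44 bis(silyl ether) of the target
Conditions: LiCl, DMSO, 60 °C; then dilute HCl
Reagents that add atoms: none
Why: Chloride SN2 demethylation of the vinylogous ester releases the 3-acyltetronic acid.

Step 31
Reactants: 44 bis(silyl ether)
Product: 45 target CNP0259772.1
Conditions: HF·pyridine, THF/pyridine, 0 → 23 °C
Reagents that add atoms: none
Why: Fluoride-mediated cleavage of both secondary silyl ethers gives the diol without affecting the acyltetronic acid.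

**Compound list**

1 | 3-[(tert-butyldimethylsilyl)oxy]propanal | O=CCCO[Si](C)(C)C(C)(C)C | starting material
2 | (2E)-5-[(tert-butyldimethylsilyl)oxy]pent-2-enal | O=C/C=C/CCO[Si](C)(C)C(C)(C)C | intermediate
3 | tert-butyl methyl propanedioate | COC(=O)CC(=O)OC(C)(C)C | starting material
4 | tert-butyl methyl 2-[(3S)-1-[(tert-butyldimethylsilyl)oxy]-5-oxopentan-3-yl]propanedioate (both epimers at the malonate carbon) | CC(C)(C)[Si](C)(C)OCC[C@H](C(C(=O)OC)C(=O)OC(C)(C)C)CC=O | intermediate
5 | tert-butyl methyl 2-[(3R)-1-[(tert-butyldimethylsilyl)oxy]hex-5-en-3-yl]propanedioate (both epimers at the malonate carbon) | CC(C)(C)[Si](C)(C)OCC[C@H](C(C(=O)OC)C(=O)OC(C)(C)C)CC=C | intermediate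
6 | tert-butyl methyl 2-[(3R)-1-hydroxyhex-5-en-3-yl]propanedioate | OCC[C@H](C(C(=O)OC)C(=O)OC(C)(C)C)CC=C | intermediate
7 | tert-butyl (4R)-2-oxo-4-(prop-2-en-1-yl)oxane-3-carboxylate (C3 epimerisable, 3,4-trans predominant) | O=C1OCC[C@@H](CC=C)C1C(=O)OC(C)(C)C | intermediate
8 | tert-butyl (3S,4R)-2-oxo-4-(prop-2-en-1-yl)-3-{[(triisopropylsilyl)oxy]methyl}oxane-3-carboxylate (CH2OSi trans to allyl) | O=C1OCC[C@@H](CC=C)[C@@]1(CO[Si](C(C)C)(C(C)C)C(C)C)C(=O)OC(C)(C)C | intermediate
9 | tert-butyl (3S,4R)-2-hydroxy-4-(prop-2-en-1-yl)-3-{[(triisopropylsilyl)oxy]methyl}oxane-3-carboxylate (both anomers) | OC1OCC[C@@H](CC=C)[C@@]1(CO[Si](C(C)C)(C(C)C)C(C)C)C(=O)OC(C)(C)C | intermediate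
10 | 5-tert-butyl 1-methyl (2Z,4R)-4-[(3R)-1-hydroxyhex-5-en-3-yl]-4-{[(triisopropylsilyl)oxy]methyl}pent-2-enedioate | COC(=O)/C=C\[C@](CO[Si](C(C)C)(C(C)C)C(C)C)(C(=O)OC(C)(C)C)[C@H](CC=C)CCO | intermediate
11 | tert-butyl (3R)-3-[(3R)-1-hydroxyhex-5-en-3-yl]-6-oxo-3,6-dihydro-2H-pyran-3-carboxylate | O=C1OC[C@](C(=O)OC(C)(C)C)(C=C1)[C@H](CC=C)CCO | intermediate
12 | tert-butyl (3R)-6-oxo-3-[(3R)-1-oxohex-5-en-3-yl]-3,6-dihydro-2H-pyran-3-carboxylate | O=C1OC[C@](C(=O)OC(C)(C)C)(C=C1)[C@H](CC=C)CC=O | intermediate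
13 | tert-butyl (3R)-6-oxo-3-[(2E,5R)-1-oxoocta-2,7-dien-5-yl]-3,6-dihydro-2H-pyran-3-carboxylate | O=C1OC[C@](C(=O)OC(C)(C)C)(C=C1)[C@H](CC=C)C/C=C/C=O | intermediate
14 | tert-butyl (3R)-3-[(4R,6E,8E)-10-ethoxy-9-methyl-10-oxodeca-1,6,8-trien-4-yl]-6-oxo-3,6-dihydro-2H-pyran-3-carboxylate | O=C1OC[C@](C(=O)OC(C)(C)C)(C=C1)[C@H](CC=C)C/C=C/C=C(\C)C(=O)OCC | intermediate
15 | lithium trienolate of 14 (ε-deprotonated; new C=C next to the stereocentre Z, central C=C E) | O=C1OC[C@](C(=O)OC(C)(C)C)(C=C1)[C@H](CC=C)/C=C\C=C\C(C)=C([O-])OCC.[Li+] | intermediate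
16 | lithium lactone enolate after the conjugate addition: ring B closed, cis-fused to the lactone, (Z)-2-methylpropenoate arm on C4a | CC(C)(C)OC(=O)[C@@]1(COC([O-])=C2)[C@H]2[C@@H](/C=C(/C)C(=O)OCC)C=C[C@H]1CC=C.[Li+] | intermediate
17 | tert-butyl 6-methyl-7-oxo-2β-(prop-2-en-1-yl)-1,2,4a,7,8,8a-hexahydronaphthalene-1β-carboxylate whose C8 carboxyl is lactonised onto the 1α-CH2O group (δ-lactone; 4a-H α, 8a-H β; C8 epimerisable or enolised) | CC(C)(C)OC(=O)[C@@]1(COC2=O)[C@@H]3C2C(=O)C(C)=C[C@H]3C=C[C@H]1CC=C | intermediate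
18 | 8-carboxylic acid from lactone opening of 17: 1β-tert-butoxycarbonyl-1α-(hydroxymethyl)-6-methyl-7-oxo-2β-allyl-hexahydronaphthalene-8-carboxylic acid | CC(C)(C)OC(=O)[C@@]1(CO)[C@@H]2C(C(=O)O)C(=O)C(C)=C[C@H]2C=C[C@H]1CC=C | intermediate
19 | tert-butyl 1α-(hydroxymethyl)-6-methyl-7-oxo-2β-(prop-2-en-1-yl)-1,2,4a,7,8,8a-hexahydronaphthalene-1β-carboxylate (4a-H α, 8a-H β) | CC(C)(C)OC(=O)[C@@]1(CO)[C@@H]2CC(=O)C(C)=C[C@H]2C=C[C@H]1CC=C | intermediate
20 | tert-butyl 1α-[(methanesulfonyloxy)methyl]-6-methyl-7-oxo-2β-(prop-2-en-1-yl)-1,2,4a,7,8,8a-hexahydronaphthalene-1β-carboxylate (4a-H α, 8a-H β) | CC(C)(C)OC(=O)[C@@]1(COS(C)(=O)=O)[C@@H]2CC(=O)C(C)=C[C@H]2C=C[C@H]1CC=C | intermediate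
21 | tert-butyl 7α-hydroxy-1α-[(methanesulfonyloxy)methyl]-6-methyl-2β-(prop-2-en-1-yl)-1,2,4a,7,8,8a-hexahydronaphthalene-1β-carboxylate (4a-H α, 8a-H β) | CC(C)(C)OC(=O)[C@@]1(COS(C)(=O)=O)[C@@H]2C[C@H](O)C(C)=C[C@H]2C=C[C@H]1CC=C | intermediate
22 | tert-butyl 5α,6α-epoxy-7α-hydroxy-1α-[(methanesulfonyloxy)methyl]-6β-methyl-2β-(prop-2-en-1-yl)-1,2,4a,5,6,7,8,8a-octahydronaphthalene-1β-carboxylate (4a-H α, 8a-H β) | CC(C)(C)OC(=O)[C@@]1(COS(C)(=O)=O)[C@@H]2C[C@H](O)[C@]3(C)O[C@@H]3[C@H]2C=C[C@H]1CC=C | intermediate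
23 | tert-butyl 5α-[(tert-butyldimethylsilyl)oxy]-1α-[(methanesulfonyloxy)methyl]-6α-methyl-7-oxo-2β-(prop-2-en-1-yl)-1,2,4a,5,6,7,8,8a-octahydronaphthalene-1β-carboxylate (4a-H α, 8a-H β) | CC(C)(C)OC(=O)[C@@]1(COS(C)(=O)=O)[C@@H]2CC(=O)[C@H](C)[C@H](O[Si](C)(C)C(C)(C)C)[C@H]2C=C[C@H]1CC=C | intermediate
24 | tert-butyl 5α-[(tert-butyldimethylsilyl)oxy]-7α-hydroxy-1α-[(methanesulfonyloxy)methyl]-6α-methyl-2β-(prop-2-en-1-yl)-1,2,4a,5,6,7,8,8a-octahydronaphthalene-1β-carboxylate (4a-H α, 8a-H β) | CC(C)(C)OC(=O)[C@@]1(COS(C)(=O)=O)[C@@H]2C[C@H](O)[C@H](C)[C@H](O[Si](C)(C)C(C)(C)C)[C@H]2C=C[C@H]1CC=C | intermediate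
25 | tert-butyl 5α,7α-bis[(tert-butyldimethylsilyl)oxy]-1α-[(methanesulfonyloxy)methyl]-6α-methyl-2β-(prop-2-en-1-yl)-1,2,4a,5,6,7,8,8a-octahydronaphthalene-1β-carboxylate (4a-H α, 8a-H β) | CC(C)(C)OC(=O)[C@@]1(COS(C)(=O)=O)[C@@H]2C[C@H](O[Si](C)(C)C(C)(C)C)[C@H](C)[C@H](O[Si](C)(C)C(C)(C)C)[C@H]2C=C[C@H]1CC=C | intermediate
26 | tert-butyl 5α,7α-bis[(tert-butyldimethylsilyl)oxy]-1α,6α-dimethyl-2β-(prop-2-en-1-yl)-1,2,4a,5,6,7,8,8a-octahydronaphthalene-1β-carboxylate (4a-H α, 8a-H β) | CC(C)(C)OC(=O)[C@@]1(C)[C@@H]2C[C@H](O[Si](C)(C)C(C)(C)C)[C@H](C)[C@H](O[Si](C)(C)C(C)(C)C)[C@H]2C=C[C@H]1CC=C | intermediate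
27 | [5α,7α-bis[(tert-butyldimethylsilyl)oxy]-1α,6α-dimethyl-2β-(prop-2-en-1-yl)-1,2,4a,5,6,7,8,8a-octahydronaphthalen-1β-yl]methanol (4a-H α, 8a-H β) | OC[C@@]1(C)[C@@H]2C[C@H](O[Si](C)(C)C(C)(C)C)[C@H](C)[C@H](O[Si](C)(C)C(C)(C)C)[C@H]2C=C[C@H]1CC=C | intermediate
28 | 5α,7α-bis[(tert-butyldimethylsilyl)oxy]-1α,6α-dimethyl-2β-(prop-2-en-1-yl)-1,2,4a,5,6,7,8,8a-octahydronaphthalene-1β-carbaldehyde (4a-H α, 8a-H β) | O=C[C@@]1(C)[C@@H]2C[C@H](O[Si](C)(C)C(C)(C)C)[C@H](C)[C@H](O[Si](C)(C)C(C)(C)C)[C@H]2C=C[C@H]1CC=C | intermediate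
29 | 4-methylphenol | Cc1ccc(O)cc1 | starting material
30 | 4-methoxy-4-methylcyclohexa-2,5-dien-1-one | COC1(C)C=CC(=O)C=C1 | intermediate
31 | (5R)-5-ethyl-4-methoxy-4-methylcyclohex-2-en-1-one (both C4 epimers) | CC[C@@H]1CC(=O)C=CC1(C)OC | intermediate
32 | (5R)-5-ethyl-4-methylcyclohex-3-en-1-one | CC[C@@H]1CC(=O)CC=C1C | intermediate
33 | lithium (5R)-5-ethyl-4-methylcyclohexa-1,3-dien-1-olate | CC[C@@H]1CC([O-])=CC=C1C.[Li+] | intermediate
34 | (5R)-5-ethyl-4-methyl-2-(prop-2-en-1-yl)cyclohex-3-en-1-one (both C2 epimers) | C=CCC1C=C(C)[C@H](CC)CC1=O | intermediate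
35 | (2R,5R)-5-ethyl-2,4-dimethyl-2-(prop-2-en-1-yl)cyclohex-3-en-1-one (2-methyl trans to 5-ethyl) | C=CC[C@]1(C)C=C(C)[C@H](CC)CC1=O | intermediate
36 | methyl prop-2-ynoate | C#CC(=O)OC | starting material
37 | lithium 3-methoxy-3-oxoprop-1-yn-1-ide | [Li+].[C-]#CC(=O)OC | intermediate
38 | methyl 3-[(1S,2R,5R)-5-ethyl-1-hydroxy-2,4-dimethyl-2-(prop-2-en-1-yl)cyclohex-3-en-1-yl]prop-2-ynoate | C=CC[C@]1(C)C=C(C)[C@H](CC)C[C@@]1(O)C#CC(=O)OC | intermediate
39 | (5S,6R,9R)-9-ethyl-4-methoxy-6,8-dimethyl-6-(prop-2-en-1-yl)-1-oxaspiro[4.5]deca-3,7-dien-2-one | CC[C@@H]1C[C@]2(OC(=O)C=C2OC)[C@](C)(CC=C)C=C1C | intermediate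
40 | 3-lithio derivative of 39 | CC[C@@H]1C[C@]2(OC(=O)C([Li])=C2OC)[C@](C)(CC=C)C=C1C | intermediate
41 | carbinol: 3-{hydroxy[decalin-1β-yl of 28]methyl} derivative of 39 (both carbinol epimers; all other centres as in 28 and 39) | CC[C@@H]1C[C@]2(OC(=O)C(C(O)[C@@]3(C)[C@@H]4C[C@H](O[Si](C)(C)C(C)(C)C)[C@H](C)[C@H](O[Si](C)(C)C(C)(C)C)[C@H]4C=C[C@H]3CC=C)=C2OC)[C@](C)(CC=C)C=C1C | intermediate
42 | ketone: 3-(decalin-1β-carbonyl) derivative of 39 (centres as in 28 and 39) | CC[C@@H]1C[C@]2(OC(=O)C(C(=O)[C@@]3(C)[C@@H]4C[C@H](O[Si](C)(C)C(C)(C)C)[C@H](C)[C@H](O[Si](C)(C)C(C)(C)C)[C@H]4C=C[C@H]3CC=C)=C2OC)[C@](C)(CC=C)C=C1C | intermediate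
43 | macrocyclic 4-O-methyl, 5,7-bis-O-(tert-butyldimethylsilyl) derivative of the target (eleven-membered ring, Z olefin) | CC[C@@H]1C[C@]23OC(=O)C(C(=O)[C@@]4(C)[C@@H]5C[C@H](O[Si](C)(C)C(C)(C)C)[C@H](C)[C@H](O[Si](C)(C)C(C)(C)C)[C@H]5C=C[C@H]4C/C=C\C[C@]2(C)C=C1C)=C3OC | intermediate
44 | 5,7-bis-O-(tert-butyldimethylsilyl) derivative of the target (free 3-acyltetronic acid) | CC[C@@H]1C[C@]23OC(=O)/C(=C(\O)[C@@]4(C)[C@@H]5C[C@H](O[Si](C)(C)C(C)(C)C)[C@H](C)[C@H](O[Si](C)(C)C(C)(C)C)[C@H]5C=C[C@H]4C/C=C\C[C@]2(C)C=C1C)C3=O | intermediate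
45 | CNP0259772.1 | CC[C@@H]1C[C@]23OC(=O)/C(=C(\O)[C@@]4(C)[C@@H]5C[C@H](O)[C@H](C)[C@H](O)[C@H]5C=C[C@H]4C/C=C\C[C@]2(C)C=C1C)C3=O | target

**Totals.** Total step count: 31 steps. Longest linear sequence: 24 steps (steps 1–19, then 27–31); the tetronate fragment (steps 20–26) is made in parallel.

**Three steps most likely to fail**

Step 10 (key annulation). What may go wrong: the amide base may add in conjugate fashion to the dienoate or the lactone, or the conjugate addition may deliver the E-configured enoate so that the acylation does not follow and the adduct is protonated or oligomerises. The fallback sets out from 14 and replaces the anionic cascade by a neutral pericyclic one. LDA and TBSCl in THF–DMPU at −78 °C trap the trienolate as the silyl ketene acetal F1, which is heated in toluene at 110 °C to undergo a thermal intramolecular Diels–Alder reaction onto the lactone double bond (the same two bonds, the same cis-annulation), giving the mixed ketal cycloadduct F2. Dilute HCl in THF hydrolyses F2 to 17, where the route is rejoined.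

Step 15 (hydride-shift rearrangement). What may go wrong: a ring-contracting alkyl shift, or capture or elimination of the tertiary cation, may compete with the 1,2-hydride shift, and the α-methyl ketone may epimerise before it is reduced. The fallback sets out from 22 and uses the other hydrogen as the migrating group. TBSCl and imidazole give the epoxy silyl ether F3. A Meinwald rearrangement (LiClO4 in Et2O, or InCl3 in THF) opens the epoxide at the tertiary carbon with suprafacial shift of H-5 to C6, giving the C5 ketone F4 with the same 6α-methyl configuration. NaBH4 reduces F4 by axial attack to the equatorial 5α-alcohol F5, and TBSOTf with 2,6-lutidine converts F5 into 25, where the route is rejoined.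

Step 29 (macrocyclic metathesis). What may go wrong: intermolecular metathesis (oligomerisation) may outrun closure of the strained eleven-membered ring, or secondary metathesis may erode the Z geometry. The fallback sets out from 27 and 39 and inverts the order of the two unions. Z-selective cross-metathesis with the same ruthenium catalyst and an excess of 39 joins the two allyl groups without ring strain to give the Z-olefin alcohol F6. Dess–Martin oxidation gives the aldehyde F7. Lithium 2,2,6,6-tetramethylpiperidide in THF at −78 °C under high dilution lithiates the tetronate C3–H in the presence of the non-enolisable aldehyde and closes the ring by intramolecular 1,2-addition to the macrocyclic carbinol F8. Dess–Martin oxidation of F8 gives 43, where the route is rejoined.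

Further compounds

F1 | step 10 | tert-butyldimethylsilyl ketene acetal of 14 (Z olefin next to the stereocentre, then E, then the ketene acetal) | O=C1OC[C@](C(=O)OC(C)(C)C)(C=C1)[C@H](CC=C)/C=C\C=C\C(C)=C(OCC)O[Si](C)(C)C(C)(C)C
F2 | step 10 | Diels–Alder adduct: 7-ethoxy-7-silyloxy mixed ketal of 17 | CC(C)(C)OC(=O)[C@@]1(COC2=O)[C@@H]3C2C(OCC)(O[Si](C)(C)C(C)(C)C)C(C)=C[C@H]3C=C[C@H]1CC=C
F3 | step 15 | 7α-O-(tert-butyldimethylsilyl) ether of epoxide 22 | CC(C)(C)OC(=O)[C@@]1(COS(C)(=O)=O)[C@@H]2C[C@H](O[Si](C)(C)C(C)(C)C)[C@]3(C)O[C@@H]3[C@H]2C=C[C@H]1CC=C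
F4 | step 15 | tert-butyl 7α-[(tert-butyldimethylsilyl)oxy]-1α-[(methanesulfonyloxy)methyl]-6α-methyl-5-oxo-2β-(prop-2-en-1-yl)-1,2,4a,5,6,7,8,8a-octahydronaphthalene-1β-carboxylate | CC(C)(C)OC(=O)[C@@]1(COS(C)(=O)=O)[C@@H]2C[C@H](O[Si](C)(C)C(C)(C)C)[C@H](C)C(=O)[C@H]2C=C[C@H]1CC=C
F5 | step 15 | 5α-hydroxy-7α-silyloxy regioisomer of 24 | CC(C)(C)OC(=O)[C@@]1(COS(C)(=O)=O)[C@@H]2C[C@H](O[Si](C)(C)C(C)(C)C)[C@H](C)[C@H](O)[C@H]2C=C[C@H]1CC=C
F6 | step 29 | Z-olefin cross-metathesis product of 27 and 39 (primary alcohol) | OC[C@@]1(C)[C@@H]2C[C@H](O[Si](C)(C)C(C)(C)C)[C@H](C)[C@H](O[Si](C)(C)C(C)(C)C)[C@H]2C=C[C@H]1C/C=C\C[C@]3(C)C=C(C)[C@H](CC)C[C@]34OC(=O)C=C4OC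
F7 | step 29 | aldehyde from F6 | O=C[C@@]1(C)[C@@H]2C[C@H](O[Si](C)(C)C(C)(C)C)[C@H](C)[C@H](O[Si](C)(C)C(C)(C)C)[C@H]2C=C[C@H]1C/C=C\C[C@]3(C)C=C(C)[C@H](CC)C[C@]34OC(=O)C=C4OC
F8 | step 29 | macrocyclic carbinol (alcohol corresponding to ketone 43, both epimers) | CC[C@@H]1C[C@]23OC(=O)C(C(O)[C@@]4(C)[C@@H]5C[C@H](O[Si](C)(C)C(C)(C)C)[C@H](C)[C@H](O[Si](C)(C)C(C)(C)C)[C@H]5C=C[C@H]4C/C=C\C[C@]2(C)C=C1C)=C3OC
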